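Assumption: atoms are numbered as in 6H-isochromene (O2, C1, C3, C4, C4a, C5 to C8, C8a; side-chain carbons C2′ and C4′), also in monocyclic precursors. The exocyclic C4a=C5 bond of 18–21 is a push–pull alkene that should equilibrate, and it is drawn as the reactive Z form.

## The problem

The target is a 7,8-dihydro-6H-isochromen-6-one. Ring A is a pyran (O2, C1, C3, C4, C4a, C8a) whose exocyclic C4a=C5 bond makes it a vinylogous γ-pyrone. Ring B is a carbocycle (C4a, C5, C6, C7, C8, C8a) that carries the only ring stereocentres: the tertiary carbinol C7 (OH, CH3) and the neighbouring C8 (H, ester). Two further stereocentres (C2′, C4′) lie in the 4-methylhexan-2-yl ester. They are too remote to control ring B and must be brought in separately.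

C7 and C8 must be set together. The C7 hydroxyl and the C8 carboxyl are cis, C8–H is α to an ester and allylic and so can epimerise, and C7 cannot be corrected once made. The compound is at once a β-hydroxy ester and an α-hydroxy ketone. Base therefore threatens retro-aldol cleavage of C7–C8 and E1cB loss of water, the latter giving an aromatic 2-benzopyrylium-6-olate. The two carboxyl groups must end up different (C8 as a hindered secondary ester, the acrylic acid free), and the chromophore exchanges O2 for nitrogen with primary amines.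

The feature the plan exploits is the cis 1,3-relation of O7 and the C8 carbonyl carbon across the C7–C8 bond of ring B. This is the retron of a cis-fused β-lactone. In addition, C5–C6(=O)–C7(CH3) is a masked 1,2-dione that can be attached to the pyrone carbonyl carbon C4a.

## Retrosynthesis

**31 to 30.** Only the O–C bond of a tert-butyl ester is cut. The acrylic carboxyl stays masked through every basic or nucleophilic step, and the last step is an acidolysis that the base-sensitive ring B should tolerate.

**30 to 22 and 27.** The acyl C–O bond of the C8 ester is cut, so that 30 becomes the cis-fused β-lactone 22 plus the side-chain alcohol 27. The neighbouring option, esterifying a free β-hydroxy acid, would need carboxyl activation, which leads back to the lactone or to elimination. Carrying the ester from the start would leave no handle for asymmetric C7–C8 bond formation. The lactone is a strained acyl donor and has the cis relation built in. The forward reaction asks for acyl attack by alkoxide 28 at low temperature, with the aldolate 29 quenched before it can fragment.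

**22 to 19 (key disconnection).** The C7–C8 bond and the O7–C(=O) bond are cut together. The precursor 19 is an achiral monocyclic keto acid without ring B. Cutting C4a=C5 instead would leave a ring closure onto the pyrone with two competing six-membered modes (C4a or C1). Cutting C7–O last would give the wrong relative configuration. The forward reaction is a catalytic aldol-lactonisation that must close ring B, set C8 by catalyst control and set C7 through the cis ring fusion.

**19 to 10 and 14.** The C4a=C5 bond is cut and the C6 carbonyl is traced back to an alkyne. Alkyne 14, as its magnesium acetylide 15, adds to the pyrone carbonyl of acid 10, and a Meyer–Schuster rearrangement turns the propargylic pyranol into the 4-ylidenepyran ketone. Alkyne 14 comes in one step from the commercial monoketal 11, which supplies C5, C6, C7 and the C7 methyl group. A metal acetylide is a hard, irreversible nucleophile for the poorly electrophilic pyrone carbonyl, where an enolate addition would be reversible.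

**10 to 5 and 6, by way of 8.** The C8–C8a bond is cut. A Negishi coupling of the Reformatsky reagent 7 (from 6) with vinyl triflate 5 installs the acetic acid unit as methyl ester 8. The methyl ester is cleaved selectively next to the tert-butyl ester.

**5 to 2 and 3, then 2 to 1.** The acrylate C=C bond is cut (Wittig reaction of ylide 3 with the aldehyde from 2), and the triflate is traced to the enolic hydroxyl of kojic acid 1. Kojic acid already holds ring A with oxygen at C8a and a one-carbon handle at C3.

**27 to 26, then 23 and 24.** The carbinol C–H bond and the C2′–C3′ bond are cut. C4′ comes from the chiral-pool bromide 23, and C2′ is set by catalyst-controlled reduction of ketone 26.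

## Roads not taken

**Alternative 1:** (the most obvious route) cuts ring A at O2–C3 and ring B at C7–O, going back to the arene A1. The forward key step is cycloisomerisation of the o-alkynylbenzaldehyde A1 to the 2-benzopyrylium-6-olate A2, followed by hydroxylative dearomatisation at C7.
- In the target C8 is an sp3 CH–CO2R and not a carbonyl, so after oxidation a hydride must still be delivered to C8 with regio- and facial control, although C1 is the usual site of nucleophilic attack on such cations.
- Catalyst-controlled hydroxylative dearomatisation is established for resorcinol-type substrates, and A1 lacks the second oxygen.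
- A1 is a hexasubstituted benzene, and its hindered ester would have to be made on a benzoic acid with two ortho substituents.
- The chosen plan sets both centres in one catalytic step from an achiral precursor.

**Alternative 2:** cuts C7–C8 intermolecularly and C4a=C5 last. The silyl ketene acetal of pyronylacetate A3 would add to the free 1,2-dione corresponding to 11 in a copper bis(oxazoline)-catalysed Mukaiyama aldol addition to give A4. The C5 methyl ketone would then condense onto the pyrone carbonyl.
- The relative configuration would rest on an open transition state and not on a ring fusion.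
- A4 is an acyclic β-hydroxy ester that would face retro-aldol cleavage under the condensation conditions.
- C5 can reach both the carbonyl carbon C4a and the Michael position C1 through six-membered transition states, so the closure is ambiguous.
- The chosen plan makes C4a=C5 first by an irreversible addition and closes ring B at the one strongly electrophilic carbonyl.

**Alternative 3:** cuts the C7–O bond last, by hydroxylation of the enolate of the 7,8-dihydro ketone A5 with an N-sulfonyloxaziridine.
- The oxidant would approach C7 anti to the C8 ester and place OH trans to it, giving the 7-epimer A6 and not the cis compound.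
- The enolate of A5 is one dehydrogenation away from the aromatic benzopyrylium olate.
- C8 would have to be set separately beforehand and kept from epimerising.
- In the chosen plan the cis relation is a consequence of the lactone ring.

Key step: step 7

## Steps

Step 1
Reactants: 1 kojic acid (5-hydroxy-2-(hydroxymethyl)-4H-pyran-4-one)
Product: 2 6-(hydroxymethyl)-4-oxo-4H-pyran-3-yl trifluoromethanesulfonate
Conditions: PhNTf2 (1.05 equiv), Et3N (1.2 equiv), DMF, 0 → 23 °C
Reagents that add atoms: N-phenylbis(trifluoromethanesulfonimide), O=S(=O)(N(c1ccccc1)S(=O)(=O)C(F)(F)F)C(F)(F)F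
Why: O-Triflation with an N-aryl triflimide; only the enolic hydroxyl (a vinylogous acid) is ionised by Et3N, and the reagent does not sulfonylate the neutral primary alcohol.

Step 2
Reactants: 2 6-(hydroxymethyl)-4-oxo-4H-pyran-3-yl trifluoromethanesulfonate; 3 tert-butyl (triphenylphosphoranylidene)acetate
Product: 5 tert-butyl (E)-3-[4-oxo-5-(trifluoromethylsulfonyloxy)-4H-pyran-2-yl]prop-2-enoate, via formyl triflate 4 (not isolated)
Conditions: activated MnO2 (10 equiv), 3 (1.3 equiv), CH2Cl2, 23 °C
Reagents that add atoms: none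
Why: Tandem oxidation–Wittig olefination; MnO2 oxidises the hydroxymethyl group, which is allylic to the pyrone double bond, and the electron-poor aldehyde 4 is trapped at once by the stabilised ylide, which should give the E-enoate and avoids handling the hydration-prone aldehyde.

Step 3
Reactants: 5 tert-butyl (E)-3-[4-oxo-5-(trifluoromethylsulfonyloxy)-4H-pyran-2-yl]prop-2-enoate; 6 methyl bromoacetate
Product: 8 methyl 2-{6-[(E)-3-tert-butoxy-3-oxoprop-1-enyl]-4-oxo-4H-pyran-3-yl}acetate, via Reformatsky reagent 7 (not isolated)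
Conditions: 6 (1.6 equiv), Zn dust (Me3SiCl-activated), THF, 40 °C; then 5, Pd(OAc)2 (5 mol %), XPhos (2-dicyclohexylphosphino-2′,4′,6′-triisopropylbiphenyl, 10 mol %), THF, 23 → 50 °C
Reagents that add atoms: none
Why: Negishi coupling of a Reformatsky reagent with a vinyl triflate under zerovalent palladium catalysis forms the C8–C8a bond; the zinc enolate is too mild to attack the tert-butyl enoate or the pyrone, and the methyl ester keeps the new carboxyl distinguishable from the acrylate.

Step 4
Reactants: 8 methyl 2-{6-[(E)-3-tert-butoxy-3-oxoprop-1-enyl]-4-oxo-4H-pyran-3-yl}acetate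
Product: 10 2-{6-[(E)-3-tert-butoxy-3-oxoprop-1-enyl]-4-oxo-4H-pyran-3-yl}acetic acid, via trimethylstannyl ester 9 (not isolated)
Conditions: Me3SnOH (3 equiv), 1,2-dichloroethane, 70 °C; then 1 M HCl work-up
Reagents that add atoms: trimethyltin hydroxide, C[Sn](C)(C)O
Why: Trimethyltin hydroxide cleaves methyl esters under nearly neutral conditions and should leave the tert-butyl ester and the hydroxide-sensitive pyrone untouched.

Step 5
Reactants: 11 3,3-dimethoxybutan-2-one
Product: 14 3,3-dimethoxybut-1-yne, via enol phosphate 12 (not isolated), via lithium acetylide 13 (not isolated)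
Conditions: LDA (1.1 equiv), THF, −78 °C; ClP(O)(OEt)2 (1.1 equiv), −78 → 23 °C; LDA (2.3 equiv), −78 → 23 °C; H2O
Reagents that add atoms: none
Why: Conversion of a methyl ketone into a terminal alkyne by O-phosphorylation of the kinetic enolate and base-induced elimination of phosphate; the ketone can enolise only toward its methyl group, and the ketal carbon is the future C7 carbonyl.

Step 6
Reactants: 10 2-{6-[(E)-3-tert-butoxy-3-oxoprop-1-enyl]-4-oxo-4H-pyran-3-yl}acetic acid; 14 3,3-dimethoxybut-1-yne
Product: 19 2-{(4Z)-6-[(E)-3-tert-butoxy-3-oxoprop-1-enyl]-4-(2,3-dioxobutylidene)-4H-pyran-3-yl}acetic acid, via alkynylmagnesium chloride 15 (not isolated), via lithium carboxylate 16 (not isolated), via pyranol adduct 17 (not isolated), via keto ketal acid 18 (not isolated)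
Conditions: 14 (2.2 equiv), i-PrMgCl (2.1 equiv), THF, 0 → 23 °C; 10 pre-treated with LiHMDS (1.0 equiv, THF, −78 °C) and LaCl3·2LiCl (1.1 equiv), added at −40 °C; −40 → 0 °C; then 1 M HCl, THF, 0 → 23 °C
Reagents that add atoms: water, O
Why: Magnesiation of the terminal alkyne 14 with i-PrMgCl gives the weakly basic alkynylmagnesium chloride 15, whose 1,2-addition to the pyrone carbonyl C4a is promoted by the soluble Lewis acid LaCl3·2LiCl (the carboxyl is protected as its lithium salt 16); a Meyer–Schuster rearrangement follows, in which acid ionises pyranol 17 to a 4-alkynylpyrylium ion, water adds at C6, and tautomerisation gives the 4-ylidenepyran ketone 18. The same aqueous acid hydrolyses the dimethyl ketal to the 1,2-dione while the tert-butyl ester should survive. The E and Z forms of the push–pull C4a=C5 bond interconvert, so its geometry need not be controlled.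

Step 7
Reactants: 19 2-{(4Z)-6-[(E)-3-tert-butoxy-3-oxoprop-1-enyl]-4-(2,3-dioxobutylidene)-4H-pyran-3-yl}acetic acid
Product: 22 cis-fused β-lactone of (7R,8R)-3-[(E)-3-tert-butoxy-3-oxoprop-1-enyl]-7-hydroxy-7-methyl-6-oxo-7,8-dihydro-6H-isochromene-8-carboxylic acid (O7 to the C8 carbonyl), via mixed tosyl anhydride 20 (not isolated), via ammonium enolate 21 (not isolated)
Conditions: TsCl (1.3 equiv), i-Pr2NEt (4 equiv), LiCl (1 equiv), (R)-2-phenyl-3,4-dihydro-2H-benzo[4,5]thiazolo[3,2-a]pyrimidine [(R)-HBTM, 20 mol %], CH2Cl2, 0 → 23 °C, slow addition of 19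
Reagents that add atoms: none
Why: This is a nucleophile-catalysed aldol-lactonisation, and the closest known type is the isothiourea-catalysed intramolecular aldol-lactonisation of keto acids to carbocycle-fused β-lactones. TsCl converts 19 into 20; acyl transfer to the catalyst and deprotonation by i-Pr2NEt give the (Z)-ammonium enolate 21, in which an O···S contact holds the enolate coplanar with the catalyst and the C2 phenyl group covers one face. C8 of 21 adds to the C7 ketone (6-(enolexo)-exo-trig), which closes ring B, and the new alkoxide attacks the acylammonium carbon (4-exo-trig), which closes the β-lactone and releases the catalyst. C8 is set by the catalyst: by the accepted model the (R)-catalyst forces the ketone onto the enolate face away from the phenyl group, which corresponds to 8R. C7 is set by the ring fusion, because only the aldolate with O7 cis to the C8 acyl group can lactonise while the other can revert by retro-aldol, so 7R follows from 8R. Chemoselectivity for C7 over C6 comes from the substrate: C6 is a doubly vinylogous ester carbonyl of the 4-ylidenepyran and would give a five-membered ring, whereas C7 is an activated 1,2-dione carbonyl and gives the six-membered ring. Only the Z form of the C4a=C5 bond places C7 within reach of C8, and since the E and Z forms should interconvert (LiCl assisting), both drain into 22.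

Step 8
Reactants: 23 (S)-1-bromo-2-methylbutane; 24 N-methoxy-N-methylacetamide
Product: 26 (S)-4-methylhexan-2-one, via Grignard reagent 25 (not isolated)
Conditions: Mg turnings, THF, 23 → 45 °C; then 24 (0.9 equiv), THF, 0 °C; 1 M HCl
Reagents that add atoms: none
Why: Weinreb ketone synthesis; the N-methoxy-N-methylamide prevents over-addition, and the C4′ stereocentre comes unchanged from the chiral-pool bromide because it is not involved in the reaction.

Step 9
Reactants: 26 (S)-4-methylhexan-2-one
Product: 27 (2S,4S)-4-methylhexan-2-ol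
Conditions: alcohol dehydrogenase ADH-A from Rhodococcus ruber (Prelog-selective), NAD+ (cat.), 2-propanol (15% v/v), phosphate buffer pH 7.5, 30 °C
Reagents that add atoms: none
Why: Enzymatic ketone reduction with coupled-substrate cofactor recycling; hydride is delivered to the Re face of the methyl ketone (Prelog rule), so C2′ should become S under catalyst control regardless of the remote C4′ centre.

Step 10
Reactants: 22 cis-fused β-lactone of (7R,8R)-3-[(E)-3-tert-butoxy-3-oxoprop-1-enyl]-7-hydroxy-7-methyl-6-oxo-7,8-dihydro-6H-isochromene-8-carboxylic acid; 27 (2S,4S)-4-methylhexan-2-ol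
Product: 30 (2S,4S)-4-methylhexan-2-yl (7R,8R)-3-[(E)-3-tert-butoxy-3-oxoprop-1-enyl]-7-hydroxy-7-methyl-6-oxo-7,8-dihydro-6H-isochromene-8-carboxylate, via lithium alkoxide 28 (not isolated), via lithium aldolate 29 (not isolated)
Conditions: 27 (1.5 equiv), n-BuLi (1.2 equiv), THF, −78 °C; then 22, −78 → −50 °C; AcOH (2 equiv), −78 °C
Reagents that add atoms: none
Why: Alkoxide opening of a β-lactone by acyl–oxygen cleavage, driven by ring strain, forms the hindered secondary ester without activating a free β-hydroxy acid. The C7–O and C2′–O bonds are not touched, so all four stereocentres are retained and the cis relation of O7 and the C8 ester is that of the lactone. Low temperature and an acidic quench of 29 are meant to suppress retro-aldol cleavage and elimination.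

Step 11
Reactants: 30 (2S,4S)-4-methylhexan-2-yl (7R,8R)-3-[(E)-3-tert-butoxy-3-oxoprop-1-enyl]-7-hydroxy-7-methyl-6-oxo-7,8-dihydro-6H-isochromene-8-carboxylate
Product: 31 (E)-3-[(7R,8R)-7-hydroxy-7-methyl-8-{[(2S,4S)-4-methylhexan-2-yl]oxycarbonyl}-6-oxo-7,8-dihydro-6H-isochromen-3-yl]prop-2-enoic acid (CNP0114760.1)
Conditions: CF3CO2H/CH2Cl2 (1:4), 0 → 23 °C
Reagents that add atoms: none
Why: Acidolysis of the tert-butyl ester with loss of 2-methylpropene; no base is used, and the secondary alkyl ester, the tertiary α-ketol and the chromophore (protonated reversibly at O6) should withstand brief acid.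

## Compound list

1 | kojic acid, 5-hydroxy-2-(hydroxymethyl)-4H-pyran-4-one | OCC1=CC(=O)C(O)=CO1 | starting material
2 | 6-(hydroxymethyl)-4-oxo-4H-pyran-3-yl trifluoromethanesulfonate | OCC1=CC(=O)C(OS(=O)(=O)C(F)(F)F)=CO1 | intermediate
3 | tert-butyl (triphenylphosphoranylidene)acetate | CC(C)(C)OC(=O)C=P(c1ccccc1)(c1ccccc1)c1ccccc1 | starting material
4 | 6-formyl-4-oxo-4H-pyran-3-yl trifluoromethanesulfonate | O=CC1=CC(=O)C(OS(=O)(=O)C(F)(F)F)=CO1 | intermediate
5 | tert-butyl (E)-3-[4-oxo-5-(trifluoromethylsulfonyloxy)-4H-pyran-2-yl]prop-2-enoate | CC(C)(C)OC(=O)/C=C/C1=CC(=O)C(OS(=O)(=O)C(F)(F)F)=CO1 | intermediate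
6 | methyl bromoacetate | COC(=O)CBr | starting material
7 | bromo(2-methoxy-2-oxoethyl)zinc | COC(=O)C[Zn]Br | intermediate
8 | methyl 2-{6-[(E)-3-tert-butoxy-3-oxoprop-1-enyl]-4-oxo-4H-pyran-3-yl}acetate | COC(=O)CC1=COC(/C=C/C(=O)OC(C)(C)C)=CC1=O | intermediate
9 | trimethylstannyl 2-{6-[(E)-3-tert-butoxy-3-oxoprop-1-enyl]-4-oxo-4H-pyran-3-yl}acetate | C[Sn](C)(C)OC(=O)CC1=COC(/C=C/C(=O)OC(C)(C)C)=CC1=O | intermediate
10 | 2-{6-[(E)-3-tert-butoxy-3-oxoprop-1-enyl]-4-oxo-4H-pyran-3-yl}acetic acid | OC(=O)CC1=COC(/C=C/C(=O)OC(C)(C)C)=CC1=O | intermediate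
11 | 3,3-dimethoxybutan-2-one | CC(=O)C(C)(OC)OC | starting material
12 | diethyl 3,3-dimethoxybut-1-en-2-yl phosphate | C=C(OP(=O)(OCC)OCC)C(C)(OC)OC | intermediate
13 | lithium 3,3-dimethoxybut-1-yn-1-ide | [Li]C#CC(C)(OC)OC | intermediate
14 | 3,3-dimethoxybut-1-yne | C#CC(C)(OC)OC | intermediate
15 | chloro(3,3-dimethoxybut-1-ynyl)magnesium | Cl[Mg]C#CC(C)(OC)OC | intermediate
16 | lithium 2-{6-[(E)-3-tert-butoxy-3-oxoprop-1-enyl]-4-oxo-4H-pyran-3-yl}acetate | [Li+].[O-]C(=O)CC1=COC(/C=C/C(=O)OC(C)(C)C)=CC1=O | intermediate
17 | 2-{6-[(E)-3-tert-butoxy-3-oxoprop-1-enyl]-4-(3,3-dimethoxybut-1-ynyl)-4-hydroxy-4H-pyran-3-yl}acetic acid (racemic at the pyran C4, which becomes sp2 in the same step) | CC(C)(C)OC(=O)/C=C/C1=CC(O)(C#CC(C)(OC)OC)C(CC(O)=O)=CO1 | intermediate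
18 | 2-{(4Z)-6-[(E)-3-tert-butoxy-3-oxoprop-1-enyl]-4-(3,3-dimethoxy-2-oxobutylidene)-4H-pyran-3-yl}acetic acid | CC(C)(C)OC(=O)/C=C/C1=C/C(=C/C(=O)C(C)(OC)OC)C(CC(O)=O)=CO1 | intermediate
19 | 2-{(4Z)-6-[(E)-3-tert-butoxy-3-oxoprop-1-enyl]-4-(2,3-dioxobutylidene)-4H-pyran-3-yl}acetic acid | CC(C)(C)OC(=O)/C=C/C1=C/C(=C/C(=O)C(C)=O)C(CC(O)=O)=CO1 | intermediate
20 | mixed anhydride of 19 with 4-methylbenzenesulfonic acid | CC(C)(C)OC(=O)/C=C/C1=C/C(=C/C(=O)C(C)=O)C(CC(=O)OS(=O)(=O)c2ccc(C)cc2)=CO1 | intermediate
21 | zwitterionic (Z)-ammonium enolate formed from 19 and (R)-HBTM (acyl group on the amidine nitrogen next to C2 of the catalyst) | CC(C)(C)OC(=O)/C=C/C1=C/C(=C/C(=O)C(C)=O)C(/C=C(/[N+]2=C3Sc4ccccc4N3CC[C@@H]2c2ccccc2)[O-])=CO1 | intermediate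
22 | cis-fused β-lactone of (7R,8R)-3-[(E)-3-tert-butoxy-3-oxoprop-1-enyl]-7-hydroxy-7-methyl-6-oxo-7,8-dihydro-6H-isochromene-8-carboxylic acid | O=C3[C@@H]1C2=COC(/C=C/C(=O)OC(C)(C)C)=CC2=CC(=O)[C@]1(C)O3 | intermediate
23 | (S)-1-bromo-2-methylbutane | CC[C@H](C)CBr | starting material
24 | N-methoxy-N-methylacetamide | CC(=O)N(C)OC | starting material
25 | [(S)-2-methylbutyl]magnesium bromide | CC[C@H](C)C[Mg]Br | intermediate
26 | (S)-4-methylhexan-2-one | CC[C@H](C)CC(C)=O | intermediate
27 | (2S,4S)-4-methylhexan-2-ol | CC[C@H](C)C[C@H](C)O | intermediate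
28 | lithium (2S,4S)-4-methylhexan-2-olate | CC[C@H](C)C[C@H](C)O[Li] | intermediate
29 | lithium 7-alkoxide of 30 | CC[C@H](C)C[C@H](C)OC(=O)[C@@H]1C2=COC(/C=C/C(=O)OC(C)(C)C)=CC2=CC(=O)[C@]1(C)O[Li] | intermediate
30 | (2S,4S)-4-methylhexan-2-yl (7R,8R)-3-[(E)-3-tert-butoxy-3-oxoprop-1-enyl]-7-hydroxy-7-methyl-6-oxo-7,8-dihydro-6H-isochromene-8-carboxylate | CC[C@H](C)C[C@H](C)OC(=O)[C@@H]1C2=COC(/C=C/C(=O)OC(C)(C)C)=CC2=CC(=O)[C@]1(C)O | intermediate
31 | (E)-3-[(7R,8R)-7-hydroxy-7-methyl-8-{[(2S,4S)-4-methylhexan-2-yl]oxycarbonyl}-6-oxo-7,8-dihydro-6H-isochromen-3-yl]prop-2-enoic acid | CC[C@H](C)C[C@H](C)OC(=O)[C@@H]1C2=COC(/C=C/C(=O)O)=CC2=CC(=O)[C@]1(C)O | target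

## Step count and risks

Total step count: 11. Longest linear sequence: 8 steps (steps 1, 2, 3, 4, 6, 7, 10, 11, from kojic acid 1).

**Step 7 (key step).**
- What may go wrong: the aldol step may lag behind other reactions of the activated acid, because the reactive Z form of the C4a=C5 bond is probably the minor geometric isomer and the C7 carbonyl must twist out of conjugation. The strained lactone 22 may also lose CO2 toward an aromatic benzopyrylium olate. The sense of induction rests on the accepted catalyst model and is not verified for this substrate; the (S)-catalyst is equally available.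
- Fallback (avoids any β-lactone): starting from 19, the carboxylate is alkylated under Mitsunobu conditions (PPh3, diisopropyl azodicarboxylate) with (2R,4S)-4-methylhexan-2-ol F1, obtained from 26 with an anti-Prelog alcohol dehydrogenase (Lactobacillus kefir). Inversion at C2′ gives the keto ester (2S,4S)-4-methylhexan-2-yl 2-{(4Z)-6-[(E)-3-tert-butoxy-3-oxoprop-1-enyl]-4-(2,3-dioxobutylidene)-4H-pyran-3-yl}acetate F2. An intramolecular ester aldol addition under equilibrating conditions (KOtBu, 0.2 equiv, THF, −40 °C, AcOH quench) should then give the cis aldols, namely 30 and its (7S,8S)-diastereomer F3. These are separated by chromatography, with the enantiopure side chain serving as internal resolving group. The route is rejoined at 30.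

**Step 10.**
- What may go wrong: retro-aldol cleavage of the C7–C8 bond in the lithium aldolate, which would erode both ring stereocentres, or elimination of water after deprotonation at C8. A slow attack of the hindered alkoxide makes both more likely.
- Fallback: starting from 22, hydrolysis (LiOH, THF/H2O, 0 °C, then pH 3) gives the hydroxy acid (7R,8R)-3-[(E)-3-tert-butoxy-3-oxoprop-1-enyl]-7-hydroxy-7-methyl-6-oxo-7,8-dihydro-6H-isochromene-8-carboxylic acid F4. (2R,4S)-4-Methylhexan-2-ol F5 (the same alcohol as F1, made in the same way) is converted with MsCl and Et3N into (2R,4S)-4-methylhexan-2-yl methanesulfonate F6. The caesium salt of F4 (Cs2CO3, DMF, 23 °C) is O-alkylated by F6 with inversion at C2′, so the carboxyl group is never activated. The route is rejoined at 30.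

**Step 6.**
- What may go wrong: poor conversion at the doubly vinylogous pyrone carbonyl once the neighbouring carboxylate is present (aggregation, lowered electrophilicity), with addition at C1 or at the tert-butyl ester taking over.
- Fallback (changes the order of the C–C bond formations): starting from 5 and 14, the alkynylmagnesium chloride 15 is added in the presence of LaCl3·2LiCl (THF, −40 °C) to the triflate 5, which has no acidic or anionic group. Meyer–Schuster rearrangement under buffered acid (pyridinium 4-toluenesulfonate, wet CH2Cl2) that leaves the dimethyl ketal in place gives tert-butyl (E)-3-[(4Z)-4-(3,3-dimethoxy-2-oxobutylidene)-5-(trifluoromethylsulfonyloxy)-4H-pyran-2-yl]prop-2-enoate F7. Negishi coupling with 7 as in step 3 gives the methyl ester methyl 2-{(4Z)-6-[(E)-3-tert-butoxy-3-oxoprop-1-enyl]-4-(3,3-dimethoxy-2-oxobutylidene)-4H-pyran-3-yl}acetate F8. Me3SnOH as in step 4 gives 18, and 1 M HCl in THF gives 19, where the route is rejoined.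

**Step 3.**
- What may go wrong: S–O cleavage of the electron-poor vinyl triflate by the zinc enolate, or slow transmetalation leading to loss of the triflate without C–C bond formation.
- Fallback: starting from 5, Suzuki coupling with (E)-2-(2-ethoxyvinyl)-4,4,5,5-tetramethyl-1,3,2-dioxaborolane (Pd(PPh3)4, K3PO4, dioxane/H2O, 60 °C) gives the enol ether tert-butyl (E)-3-{5-[(E)-2-ethoxyvinyl]-4-oxo-4H-pyran-2-yl}prop-2-enoate F9. Hydrolysis (aqueous HCO2H, THF) gives the aldehyde tert-butyl (E)-3-[4-oxo-5-(2-oxoethyl)-4H-pyran-2-yl]prop-2-enoate F10. Pinnick oxidation (NaClO2, NaH2PO4, 2-methylbut-2-ene, t-BuOH/H2O) gives 10, where the route is rejoined.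

## Further compounds

F1 | step 7 | (2R,4S)-4-methylhexan-2-ol | CC[C@H](C)C[C@@H](C)O
F2 | step 7 | (2S,4S)-4-methylhexan-2-yl 2-{(4Z)-6-[(E)-3-tert-butoxy-3-oxoprop-1-enyl]-4-(2,3-dioxobutylidene)-4H-pyran-3-yl}acetate | CC(C)(C)OC(=O)/C=C/C1=C/C(=C/C(=O)C(C)=O)C(CC(=O)O[C@@H](C)C[C@@H](C)CC)=CO1
F3 | step 7 | (2S,4S)-4-methylhexan-2-yl (7S,8S)-3-[(E)-3-tert-butoxy-3-oxoprop-1-enyl]-7-hydroxy-7-methyl-6-oxo-7,8-dihydro-6H-isochromene-8-carboxylate | CC[C@H](C)C[C@H](C)OC(=O)[C@H]1C2=COC(/C=C/C(=O)OC(C)(C)C)=CC2=CC(=O)[C@@]1(C)O
F4 | step 10 | (7R,8R)-3-[(E)-3-tert-butoxy-3-oxoprop-1-enyl]-7-hydroxy-7-methyl-6-oxo-7,8-dihydro-6H-isochromene-8-carboxylic acid | OC(=O)[C@@H]1C2=COC(/C=C/C(=O)OC(C)(C)C)=CC2=CC(=O)[C@]1(C)O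
F5 | step 10 | (2R,4S)-4-methylhexan-2-ol | CC[C@H](C)C[C@@H](C)O
F6 | step 10 | (2R,4S)-4-methylhexan-2-yl methanesulfonate | CC[C@H](C)C[C@@H](C)OS(C)(=O)=O
F7 | step 6 | tert-butyl (E)-3-[(4Z)-4-(3,3-dimethoxy-2-oxobutylidene)-5-(trifluoromethylsulfonyloxy)-4H-pyran-2-yl]prop-2-enoate | CC(C)(C)OC(=O)/C=C/C1=C/C(=C/C(=O)C(C)(OC)OC)C(OS(=O)(=O)C(F)(F)F)=CO1
F8 | step 6 | methyl 2-{(4Z)-6-[(E)-3-tert-butoxy-3-oxoprop-1-enyl]-4-(3,3-dimethoxy-2-oxobutylidene)-4H-pyran-3-yl}acetate | CC(C)(C)OC(=O)/C=C/C1=C/C(=C/C(=O)C(C)(OC)OC)C(CC(=O)OC)=CO1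
F9 | step 3 | tert-butyl (E)-3-{5-[(E)-2-ethoxyvinyl]-4-oxo-4H-pyran-2-yl}prop-2-enoate | CCO/C=C/C1=COC(/C=C/C(=O)OC(C)(C)C)=CC1=O
F10 | step 3 | tert-butyl (E)-3-[4-oxo-5-(2-oxoethyl)-4H-pyran-2-yl]prop-2-enoate | O=CCC1=COC(/C=C/C(=O)OC(C)(C)C)=CC1=O
A1 | alternative 1 | (2S,4S)-4-methylhexan-2-yl 5-[(E)-5-tert-butoxy-5-oxopent-3-en-1-ynyl]-6-formyl-3-hydroxy-2-methylbenzoate | CC[C@H](C)C[C@H](C)OC(=O)c1c(C)c(O)cc(C#C/C=C/C(=O)OC(C)(C)C)c1C=O
A2 | alternative 1 | (2S,4S)-4-methylhexan-2-yl 3-[(E)-3-tert-butoxy-3-oxoprop-1-enyl]-7-methyl-6-oxo-6H-isochromene-8-carboxylate | CC[C@H](C)C[C@H](C)OC(=O)C1=C(C)C(=O)C=C2C=C(/C=C/C(=O)OC(C)(C)C)OC=C12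
A3 | alternative 2 | (2S,4S)-4-methylhexan-2-yl 2-{6-[(E)-3-tert-butoxy-3-oxoprop-1-enyl]-4-oxo-4H-pyran-3-yl}acetate | CC[C@H](C)C[C@H](C)OC(=O)CC1=COC(/C=C/C(=O)OC(C)(C)C)=CC1=O
A4 | alternative 2 | (2S,4S)-4-methylhexan-2-yl (2R,3R)-2-{6-[(E)-3-tert-butoxy-3-oxoprop-1-enyl]-4-oxo-4H-pyran-3-yl}-3-hydroxy-3-methyl-4-oxopentanoate | CC[C@H](C)C[C@H](C)OC(=O)[C@H](C1=COC(/C=C/C(=O)OC(C)(C)C)=CC1=O)[C@@](C)(O)C(C)=O
A5 | alternative 3 | (2S,4S)-4-methylhexan-2-yl (8S)-3-[(E)-3-tert-butoxy-3-oxoprop-1-enyl]-7-methyl-6-oxo-7,8-dihydro-6H-isochromene-8-carboxylate (either configuration at C7) | CC[C@H](C)C[C@H](C)OC(=O)[C@@H]1C2=COC(/C=C/C(=O)OC(C)(C)C)=CC2=CC(=O)C1C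
A6 | alternative 3 | (2S,4S)-4-methylhexan-2-yl (7S,8R)-3-[(E)-3-tert-butoxy-3-oxoprop-1-enyl]-7-hydroxy-7-methyl-6-oxo-7,8-dihydro-6H-isochromene-8-carboxylate | CC[C@H](C)C[C@H](C)OC(=O)[C@@H]1C2=COC(/C=C/C(=O)OC(C)(C)C)=CC2=CC(=O)[C@@]1(C)O
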